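## Retrosynthetic overview

- The target (26) ⇒ final endo [4+2] between the α‑methylene lactone of ent‑1β‑hydroxyalantolactone (12) and the 5‑acetoxycyclopentadiene unveiled from hydroxy acetate 25 (C13–C1′ and C11–C3′; norbornene formed last).
- Diene half 25 ⇒ cross‑conjugated dienone 21 by a silyl‑intercepted photo‑Nazarov closure (C4′–C5′, five‑membered ring), then ¹O₂ γ‑oxygenation and OH‑directed reduction.
- 21 ⇒ (S)‑carvone by γ‑photooxygenation, OH‑directed hydrogenation, lactonisation, one‑carbon ring expansion and carbonylative coupling (six‑ring → lactone → seven‑ring → five‑ring).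
- Dienophile half 12 ⇒ Δ5‑8‑ketone 8 (lactone last) ⇒ ring‑closing metathesis (ring B) on a ring‑A fragment from (S)‑carvone (double C6 alkylation, Criegee excision of the isopropenyl group).
- Every stereocentre is relayed from C5 of (S)‑(+)‑carvone by substrate control.

Assumption: the SMILES is taken literally; its eudesmanolide half is (1S,4R,7S,8S,10S), the mirror image of natural 1β‑hydroxyalantolactone, so both halves are built in the antipodal series from (S)‑(+)‑carvone. Only route compounds are numbered; reagents are given by name and SMILES.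

## Route

### Dienophile half (eudesmane numbering)

Step 1
Reactants: 1, (S)‑(+)‑carvone
Product: 2, 6‑methylcarvone (6‑Me mainly trans to isopropenyl; the epimer mixture is inconsequential)
Conditions: LDA, THF, −78 °C; MeI, −78 → 0 °C
Reagents that add atoms: iodomethane, CI
Why: Kinetic α′‑enolate alkylation at the only enolisable α′ carbon; this centre is re‑enolised in step 2.

Step 2
Reactants: 2
Product: 3, N‑methoxy‑N‑methyl‑2‑[(1R,6R)‑1,3‑dimethyl‑2‑oxo‑6‑(prop‑1‑en‑2‑yl)cyclohex‑3‑en‑1‑yl]acetamide (amide arm trans to isopropenyl)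
Conditions: LDA, THF/DMPU, −78 °C; BrCH2C(O)N(OMe)Me, −78 → −20 °C
Reagents that add atoms: 2‑bromo‑N‑methoxy‑N‑methylacetamide, CON(C)C(=O)CBr
Why: Second enolate alkylation; the electrophile enters anti to the adjacent isopropenyl group, setting the quaternary centre (future C10) with its methyl cis to the future C1 oxygen.

Step 3
Reactants: 3
Product: 4, 2‑[(1R,6S)‑6‑acetoxy‑1,3‑dimethyl‑2‑oxocyclohex‑3‑en‑1‑yl]‑N‑methoxy‑N‑methylacetamide
Conditions: O3, CH2Cl2/MeOH, −78 °C; then Ac2O, Et3N, DMAP, 0 → 40 °C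
Reagents that add atoms: ozone, [O-][O+]=O; methanol, CO (acetate carbonyl oxygen)
Why: Ozonolysis of the electron‑rich isopropenyl group (enone untouched) and Criegee rearrangement of the α‑methoxy hydroperoxide; the ring carbon migrates to oxygen with retention, so carvone C5 becomes the C1 carbinol.

Step 4
Reactants: 4
Product: 5, 2‑[(1R,3R,6S)‑6‑acetoxy‑1,3‑dimethyl‑2‑oxocyclohexyl]‑N‑methoxy‑N‑methylacetamide (1‑Me, 3‑Me and 6‑OAc all cis)
Conditions: H2 (1 atm), 5% Pd/C, EtOAc, 0 °C
Reagents that add atoms: none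
Why: Heterogeneous cis‑hydrogenation of the enone from the face opposite the pseudo‑axial quaternary methyl gives the C4 methyl cis to the C10 methyl; this kinetic α‑centre sees no base before the ketone is removed.

Step 5
Reactants: 5
Product: 6, 2‑[(1S,3R,6S)‑6‑acetoxy‑1,3‑dimethyl‑2‑methylidenecyclohexyl]‑N‑methoxy‑N‑methylacetamide
Conditions: Zn, CH2Br2, TiCl4, THF/CH2Cl2, 0 °C → rt
Reagents that add atoms: dibromomethane, BrCBr
Why: Non‑basic Takai–Lombardo methylenation of a hindered, epimerisable ketone; C4 is now locked as an allylic centre.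

Step 6
Reactants: 6
Product: 7, 1‑[(1S,3R,6S)‑6‑hydroxy‑1,3‑dimethyl‑2‑methylidenecyclohexyl]pent‑4‑en‑2‑one
Conditions: allylMgBr (3.5 equiv), THF, −78 → −40 °C; AcOH quench at −78 °C
Reagents that add atoms: allylmagnesium bromide, C=CC[Mg]Br
Why: Weinreb ketone synthesis stops at the β,γ‑unsaturated ketone; excess Grignard also cleaves the acetate, and the cold acidic quench prevents conjugation.

Step 7
Reactants: 7
Product: 8, (1S,4R,10S)‑1‑hydroxy‑11,12,13‑trinoreudesm‑5‑en‑8‑one
Conditions: Hoveyda–Grubbs II (10 mol%), 1,4‑benzoquinone (20 mol%), toluene, 80 °C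
Reagents that add atoms: none
Why: Ring‑closing metathesis closes ring B and installs the trisubstituted C5=C6 alkene; benzoquinone suppresses Ru–H isomerisation.

Step 8
Reactants: 8
Product: 9, methyl [(1S,4R,7R,10S)‑1‑hydroxy‑8‑oxo‑11,12,13‑trinoreudesm‑5‑en‑7‑yl]acetate (arm on the face of the C10 methyl)
Conditions: LDA (2.1 equiv), THF/DMPU, −78 °C; BrCH2CO2Me (1.05 equiv); then LDA (1.1 equiv), −78 → −40 °C; AcOH, −78 °C
Reagents that add atoms: methyl bromoacetate, COC(=O)CBr
Why: α‑Alkylation of the extended dienolate at C7, then re‑formation of that dienolate and kinetic α‑protonation anti to the angular methyl; this puts the acetate arm on the methyl face and keeps the alkene at C5=C6.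

Step 9
Reactants: 9
Product: 10, (1S,4R,7R,8S,10S)‑1‑hydroxy‑13‑noreudesm‑5‑en‑12,8‑olide (cis‑fused)
Conditions: L‑Selectride (2.5 equiv), THF, −78 °C; then aq. citric acid, rt
Reagents that add atoms: none
Why: The bulky hydride attacks C8 anti to the 1,3‑related angular methyl, giving the alcohol cis to the C7 arm, which lactonises.

Step 10
Reactants: 10
Product: 11, 13‑(dimethylamino)‑11,13‑dihydro derivative of 12 (C11 epimers)
Conditions: LDA (2.2 equiv), THF, −78 °C; CH2=NMe2+ I−, −78 → 0 °C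
Reagents that add atoms: Eschenmoser's salt, C=[N+](C)C.[I-]
Why: Mannich reaction of the lactone enolate (one equivalent of base is taken by the free C1–OH).

Step 11
Reactants: 11
Product: 12, ent‑1β‑hydroxyalantolactone, (1S,4R,7S,8S,10S)‑1‑hydroxyeudesma‑5,11(13)‑dien‑12,8‑olide
Conditions: MeI, MeOH, rt; then aq. NaHCO3/EtOAc
Reagents that add atoms: none
Why: Quaternisation and E1cB elimination of trimethylamine give the exocyclic methylene.

### Diene half (guaiane numbering, primed)

Step 12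
Reactants: 1
Product: 13, trimethyl{[(5R)‑2‑methyl‑5‑(prop‑1‑en‑2‑yl)cyclohexa‑1,3‑dien‑1‑yl]oxy}silane
Conditions: MeMgBr, FeCl3 (cat.), Et2O, −20 °C; TMSCl, Et3N, DMPU
Reagents that add atoms: chlorotrimethylsilane, C[Si](C)(C)Cl
Why: Iron‑ate γ‑deprotonation gives the through‑conjugated (thermodynamic) silyl dienol ether, not the kinetic cross‑conjugated one.

Step 13
Reactants: 13
Product: 14, (4R,5S)‑4‑hydroxy‑2‑methyl‑5‑(prop‑1‑en‑2‑yl)cyclohex‑2‑en‑1‑one (OH trans to isopropenyl)
Conditions: O2, TPP (1 mol%), white LED, CH2Cl2, −78 °C; then PPh3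
Reagents that add atoms: dioxygen, O=O
Why: Sensitised ¹O₂ [4+2] addition to the 1‑siloxy diene anti to the isopropenyl group, collapse to the γ‑hydroperoxy enone and reduction (vinylogous Rubottom‑type γ‑oxygenation); this sets C8′.

Step 14
Reactants: 14
Product: 15, (4R,5R)‑4‑hydroxy‑2‑methyl‑5‑(2‑methyloxiran‑2‑yl)cyclohex‑2‑en‑1‑one (epimers at the oxirane carbon, inconsequential)
Conditions: mCPBA, NaHCO3, CH2Cl2, 0 °C
Reagents that add atoms: mCPBA, OOC(=O)c1cccc(Cl)c1
Why: Prilezhaev epoxidation is selective for the electron‑rich 1,1‑disubstituted alkene; the epoxide masks it during hydrogenation.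

Step 15
Reactants: 15
Product: 16, (2R,4R,5R)‑4‑hydroxy‑2‑methyl‑5‑(2‑methyloxiran‑2‑yl)cyclohexan‑1‑one (2‑Me trans to 4‑OH)
Conditions: H2 (1 atm), [Ir(cod)(PCy3)(py)]PF6 (5 mol%), CH2Cl2, rt
Reagents that add atoms: none
Why: Hydroxyl‑directed (Crabtree) hydrogenation delivers H2 syn to the C4–OH, so the methyl (future C10′) ends trans to oxygen and cis to the side chain, the epimer that enolate protonation would not give.

Step 16
Reactants: 16
Product: 17, (2R,4R,5S)‑4‑hydroxy‑5‑(3‑hydroxyprop‑1‑en‑2‑yl)‑2‑methylcyclohexan‑1‑one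
Conditions: Cp2TiCl2 (2.2 equiv), Mn, THF, rt
Reagents that add atoms: none
Why: Ti(III)‑mediated homolytic epoxide opening and β‑hydride elimination from the methyl group give the 2‑substituted allylic alcohol under neutral conditions, without enolising the α‑methyl ketone.

Step 17
Reactants: 17
Product: 18, (3aS,6R,7aR)‑6‑methyl‑3‑methylidenehexahydro‑1‑benzofuran‑2,5‑dione (trans‑fused)
Conditions: TEMPO (20 mol%), PhI(OAc)2 (2.5 equiv), CH2Cl2, rt
Reagents that add atoms: none
Why: Selective oxidation of the primary allylic alcohol, lactol formation with the trans‑vicinal secondary OH and further oxidation give the trans‑fused α‑methylene γ‑lactone.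

Step 18
Reactants: 18
Product: 19, (3aS,7R,8aR)‑7‑methyl‑3‑methylideneoctahydro‑2H‑cyclohepta[b]furan‑2,6‑dione
Conditions: TMSCHN2, BF3·OEt2, CH2Cl2, −78 °C; AcOH quench; SiO2
Reagents that add atoms: (trimethylsilyl)diazomethane, C[Si](C)(C)C=[N+]=[N-]
Why: Lewis‑acid‑promoted diazoalkane ring expansion (Tiffeneau–Demjanov type); the less substituted CH2 migrates, inserting C5′ away from the methyl‑bearing carbon.

Step 19
Reactants: 19
Product: 20, (3aS,7R,8aR)‑7‑methyl‑3‑methylidene‑2‑oxo‑3,3a,4,7,8,8a‑hexahydro‑2H‑cyclohepta[b]furan‑6‑yl trifluoromethanesulfonate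
Conditions: KHMDS (1.05 equiv), THF, −78 °C; PhNTf2
Reagents that add atoms: N‑phenylbis(trifluoromethanesulfonimide), O=S(=O)(N(c1ccccc1)S(=O)(=O)C(F)(F)F)C(F)(F)F
Why: Kinetic deprotonation at the unhindered C5′H2 gives the less substituted enol triflate; C10′ is untouched and is no longer α to a carbonyl afterwards.

Step 20
Reactants: 20
Product: 21, (3aS,7R,8aR)‑6‑[(2E)‑but‑2‑enoyl]‑7‑methyl‑3‑methylidene‑3,3a,4,7,8,8a‑hexahydro‑2H‑cyclohepta[b]furan‑2‑one
Conditions: Pd(PPh3)4 (5 mol%), LiCl, CO (1 atm), (E)‑Bu3SnCH=CHCH3, THF, 55 °C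
Reagents that add atoms: carbon monoxide, [C-]#[O+]; (E)‑tributyl(prop‑1‑enyl)stannane, CCCC[Sn](CCCC)(CCCC)/C=C/C
Why: Carbonylative Stille coupling of the vinyl triflate gives the cross‑conjugated divinyl ketone.

Step 21
Reactants: 21
Product: 22, (7S,8R,10R)‑2‑(trimethylsilyloxy)guaia‑1,4,11(13)‑trien‑12,8‑olide
Conditions: hν (365 nm LED), BSA (3 equiv), 2,6‑lutidinium triflate (5 mol%), degassed MeCN, 0 °C; then 45 °C, 1 h, dark
Reagents that add atoms: N,O‑bis(trimethylsilyl)acetamide, C/C(O[Si](C)(C)C)=N/[Si](C)(C)C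
Why: Proposed new method: excitation of the dienone triggers the photo‑Nazarov 4π closure (C4′–C5′) to an oxyallyl zwitterion/2‑hydroxycyclopentadiene, which is O‑silylated in situ (BSA silylates enols, not ketones) instead of tautomerising to the cyclopentenone, and brief warming lets 1,5‑H shifts funnel it to the fully substituted 1‑siloxy diene; closest known reactions are the photo‑Nazarov cyclisation of cycloalkenyl/aryl vinyl ketones and electrophile‑trapped (interrupted) Nazarov reactions.

Step 22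
Reactants: 22
Product: 23, (4S,7S,8R,10R)‑4‑hydroxy‑2‑oxoguaia‑1(5),11(13)‑dien‑12,8‑olide (4‑OH trans to the C10′ methyl face)
Conditions: O2, TPP (1 mol%), white LED, CH2Cl2, −78 °C; PPh3; wet SiO2
Reagents that add atoms: dioxygen, O=O
Why: ¹O₂ [4+2] addition across C2′/C4′ on the face anti to the C10′ methyl, then silyl‑peroxide collapse and reduction, gives the γ‑hydroxy enone (same γ‑oxygenation as step 13).

Step 23
Reactants: 23
Product: 24, (2S,4S,7S,8R,10R)‑2,4‑dihydroxyguaia‑1(5),11(13)‑dien‑12,8‑olide (1,3‑anti diol)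
Conditions: Me4NBH(OAc)3, AcOH/MeCN, −30 °C
Reagents that add atoms: none
Why: Evans–Saksena reduction: hydride is delivered intramolecularly from the C4′ alkoxyborohydride, giving the anti‑1,3‑diol (C2′–OH cis to the C10′ methyl) without touching the α‑methylene lactone.

Step 24
Reactants: 24
Product: 25, (2S,4S,7S,8R,10R)‑2‑acetoxy‑4‑hydroxyguaia‑1(5),11(13)‑dien‑12,8‑olide
Conditions: Ac2O, pyridine, DMAP (5 mol%), CH2Cl2, 0 °C
Reagents that add atoms: acetic anhydride, CC(=O)OC(C)=O
Why: Selective acylation of the secondary allylic alcohol; the tertiary alcohol stays free.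

Step 25
Reactants: 25 and 12 (3 equiv)
Product: 26, target (enantiomer as drawn)
Conditions: Burgess reagent (1.1 equiv), benzene, 35 °C, 45 min; SiO2 plug at 0 °C; then 12, BHT, ca. 2 M in toluene, 25 °C, 72 h, dark
Reagents that add atoms: none
Why: Burgess syn‑dehydration of the tertiary allylic alcohol unveils (2S,7S,8R,10R)‑2‑acetoxyguaia‑1(5),3,11(13)‑trien‑12,8‑olide, which undergoes a biomimetic normal‑demand Diels–Alder reaction with 12: endo lactone carbonyl, dienophile on the diene face anti to both the C2′ acetate and the C10′ methyl, diene on the convex (H‑7/H‑8) face of the cis‑lactone, and CH2‑13 bonding to the fully substituted C1′ so that no quaternary–quaternary bond forms.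

## Compound list

1 | (S)‑(+)‑carvone | O=C1C(C)=CC[C@H](C(C)=C)C1 | starting material
2 | 6‑methylcarvone (major trans epimer) | O=C1C(C)=CC[C@H](C(C)=C)[C@H]1C | intermediate
3 | Weinreb amide, C6 quaternary | O=C1C(C)=CC[C@H](C(C)=C)[C@@]1(C)CC(=O)N(C)OC | intermediate
4 | Criegee acetate | O=C1C(C)=CC[C@H](OC(C)=O)[C@@]1(C)CC(=O)N(C)OC | intermediate
5 | saturated ketone (all‑cis Me/Me/OAc) | O=C1[C@H](C)CC[C@H](OC(C)=O)[C@@]1(C)CC(=O)N(C)OC | intermediate
6 | exocyclic methylene amide | C=C1[C@H](C)CC[C@H](OC(C)=O)[C@@]1(C)CC(=O)N(C)OC | intermediate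
7 | allyl ketone, free C1–OH | C=C1[C@H](C)CC[C@H](O)[C@@]1(C)CC(=O)CC=C | intermediate
8 | (1S,4R,10S)‑1‑hydroxy‑11,12,13‑trinoreudesm‑5‑en‑8‑one | O=C1CC=C2[C@H](C)CC[C@H](O)[C@@]2(C)C1 | intermediate
9 | C7 acetate‑arm keto ester | O=C1[C@H](CC(=O)OC)C=C2[C@H](C)CC[C@H](O)[C@@]2(C)C1 | intermediate
10 | (1S,4R,7R,8S,10S)‑1‑hydroxy‑13‑noreudesm‑5‑en‑12,8‑olide | O=C1C[C@@H]2C=C3[C@H](C)CC[C@H](O)[C@@]3(C)C[C@@H]2O1 | intermediate
11 | 13‑dimethylamino Mannich base | O=C1C(CN(C)C)[C@@H]2C=C3[C@H](C)CC[C@H](O)[C@@]3(C)C[C@@H]2O1 | intermediate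
12 | ent‑1β‑hydroxyalantolactone | C=C1C(=O)O[C@H]2C[C@@]3(C)C(=C[C@H]21)[C@H](C)CC[C@@H]3O | intermediate
13 | carvone thermodynamic TMS dienol ether | C[Si](C)(C)OC1=C(C)C=C[C@H](C(C)=C)C1 | intermediate
14 | (4R,5S)‑4‑hydroxycarvone | O=C1C(C)=C[C@@H](O)[C@H](C(C)=C)C1 | intermediate
15 | isopropenyl epoxide | O=C1C(C)=C[C@@H](O)[C@H](C2(C)CO2)C1 | intermediate
16 | saturated epoxy ketol | O=C1[C@H](C)C[C@@H](O)[C@H](C2(C)CO2)C1 | intermediate
17 | keto diol | O=C1[C@H](C)C[C@@H](O)[C@H](C(=C)CO)C1 | intermediate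
18 | (3aS,6R,7aR)‑6‑methyl‑3‑methylidenehexahydro‑1‑benzofuran‑2,5‑dione | C=C1C(=O)O[C@@H]2C[C@@H](C)C(=O)C[C@@H]12 | intermediate
19 | (3aS,7R,8aR)‑7‑methyl‑3‑methylideneoctahydro‑2H‑cyclohepta[b]furan‑2,6‑dione | C=C1C(=O)O[C@@H]2C[C@@H](C)C(=O)CC[C@@H]12 | intermediate
20 | enol triflate | C=C1C(=O)O[C@@H]2C[C@@H](C)C(OS(=O)(=O)C(F)(F)F)=CC[C@@H]12 | intermediate
21 | cross‑conjugated dienone | C=C1C(=O)O[C@@H]2C[C@@H](C)C(C(=O)/C=C/C)=CC[C@@H]12 | intermediate
22 | 2‑(trimethylsilyloxy)guaia‑1,4,11(13)‑trien‑12,8‑olide | C=C1C(=O)O[C@@H]2C[C@@H](C)C3=C(O[Si](C)(C)C)CC(C)=C3C[C@@H]12 | intermediate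
23 | 4‑hydroxy‑2‑oxoguaia‑1(5),11(13)‑dien‑12,8‑olide | C=C1C(=O)O[C@@H]2C[C@@H](C)C3=C(C[C@@H]12)[C@@](C)(O)CC3=O | intermediate
24 | 2,4‑dihydroxyguaia‑1(5),11(13)‑dien‑12,8‑olide | C=C1C(=O)O[C@@H]2C[C@@H](C)C3=C(C[C@@H]12)[C@@](C)(O)C[C@@H]3O | intermediate
25 | 2‑acetoxy‑4‑hydroxyguaia‑1(5),11(13)‑dien‑12,8‑olide | C=C1C(=O)O[C@@H]2C[C@@H](C)C3=C(C[C@@H]12)[C@@](C)(O)C[C@@H]3OC(C)=O | intermediate
26 | target (as drawn) | C=C1C(=O)O[C@@H]2C[C@@H](C)[C@]34C[C@]5(C(=O)O[C@H]6C[C@@]7(C)C(=C[C@H]65)[C@H](C)CC[C@@H]7O)[C@H](C(C)=C3C[C@@H]12)[C@@H]4OC(C)=O | target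

(Transient diene in step 25: C=C1C(=O)O[C@@H]2C[C@@H](C)C3=C(C[C@@H]12)C(C)=C[C@@H]3OC(C)=O.)

## Step count and risks

Total: 25 steps. Longest linear sequence: 14 steps (steps 12–25); the other branch is 11 steps before the union.

Steps most likely to fail:

1. **Step 25 (dehydration / cross Diels–Alder).** The 5‑acetoxy diene can isomerise by 1,5‑H shift or react with its own lactone, and the face and regiochemistry rest on steric arguments. Fallback: mask the diene half's methylene lactone as its dimethylamine Michael adduct (made from 25), so only 12 can act as dienophile and a Lewis acid (Me2AlCl, −40 °C) can be used below the H‑shift temperature; regenerate the methylene with MeI/NaHCO3.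
2. **Step 21 (proposed silyl‑intercepted photo‑Nazarov).** Ketonisation to the enone may outrun silylation. Fallback with known chemistry: Sonogashira coupling of triflate 20 with but‑3‑yn‑2‑yl acetate, then Au(I)‑catalysed 3,3‑rearrangement/Nazarov to the 2‑acetoxycyclopentadiene, which enters step 22 in place of 22.
3. **Step 8 (C7 configuration by dienolate protonation).** The β,γ‑enone may conjugate or give the C7 epimer. Fallback: set C7 and C8 by chirality transfer instead. C‑acylate in step 2 so that metathesis gives the C9 ketone, dehydrogenate to the 5,7‑dien‑9‑one, Luche‑reduce, run a Johnson–Claisen rearrangement (C9–O to C7–C), then iodolactonise onto C8=C9 and deiodinate with Bu3SnH.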